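**Retrosynthetic overview**
1. 27 ⇐ 26 ⇐ 25 ⇐ 24 ⇐ 23 ⇐ 19. The oxirane (α-face epoxidation of C8=C9), the C7 carbinol (Luche reduction) and the O6 ester are late functional-group operations on 4β,6α-dihydroxydauc-8-en-7-one 19.
2. 19 ⇐ 18 by cutting C6–C7. Both carbons are formyl carbons (a1 + a1). Carbene umpolung of the Z-enal carbon C7 joins them in an intramolecular crossed benzoin that closes the ring C1–C10–C9–C8–C7–C6–C5.
3. Enabling feature: the vicinal O-bearing pair C6/C7 of the seven-membered ring, with C7 next to C8=C9 (the later oxirane), is an acyloin retron. The C1 and C5 arms are trans on the cyclopentane, so the rival C6–C9 bond would need a trans-bicyclo[3.3.0]octane.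
4. 18 ⇐ 11 (ozonolysis, Still–Gennari olefination, DIBAL-H, Dess–Martin) ⇐ 9 (i-Pr addition sets C4) ⇐ 6 ⇐ 4 ⇐ 1. A CBS-derived C4 carbinol carries a silicon tether, and radical cyclisation with allyl transfer sets C5 and quaternary C1.
5. Ring order: cyclopentane (present in 1), temporary oxasilolane (made in step 3, removed in step 4), cycloheptene (step 12, last ring of the carbon skeleton). The oxirane oxygen is added to it in step 17.

Key step: step 12

Remark on numbering: daucane numbering is used for all compounds. C1 is the quaternary ring-fusion carbon, and its CH3 defines the β face. C2 and C3 are ring CH2. C4 is the carbinol carbon bearing isopropyl. C5 is the ring-fusion CH. C6 bears the aroyloxy group and C7 the free OH. C8 (CH3-bearing) and C9 are the oxirane carbons. C10 is the CH2 between C9 and C1.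

Step 1
Reactants: 1 3-methylcyclopent-2-en-1-one
Product: 2 (S)-3-methylcyclopent-2-en-1-ol (C4–OH β)
Conditions: (R)-Me-CBS (10 mol %), BH3·SMe2, THF, −40 °C; MeOH, aq. work-up
Reagents that add atoms: none
Why: In the Corey–Bakshi–Shibata reduction the oxazaborolidine–borane complex binds the ketone with the alkenyl arm as the large group and delivers hydride to one face, which should set the C4 carbinol (S) as the control element for C5 and C1.

Step 2
Reactants: 2 (S)-3-methylcyclopent-2-en-1-ol; 3 (bromomethyl)chlorodimethylsilane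
Product: 4 (S)-3-methylcyclopent-2-enyl (bromomethyl)dimethylsilyl ether
Conditions: imidazole, CH2Cl2, 0 °C
Reagents that add atoms: (bromomethyl)chlorodimethylsilane, C[Si](C)(Cl)CBr
Why: Standard O-silylation of a secondary allylic alcohol with a chlorosilane installs the temporary silicon tether without touching the stereocentre.

Step 3
Reactants: 4 (S)-3-methylcyclopent-2-enyl (bromomethyl)dimethylsilyl ether; 5 allyltributylstannane
Product: 6 cis-fused 6-allyl-3,3,6-trimethyl-2-oxa-3-silabicyclo[3.3.0]octane (O4, C6 and C1–CH3 β; allyl α)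
Conditions: 5 (3 equiv, 0.5 M), AIBN (cat.), PhH, 80 °C
Reagents that add atoms: allyltributylstannane, C=CC[Sn](CCCC)(CCCC)CCCC
Why: In this Nishiyama–Stork silicon-tethered radical cyclisation followed by Keck allyl transfer, the α-silyl radical closes 5-exo on C5 on the face of O4 (cis-fused oxasilolane, sets C5) and the tertiary C1 radical takes allyl from the stannane on the convex α face anti to the new C5–C6 bond (sets quaternary C1).

Step 4
Reactants: 6 bicyclic siloxane
Product: 7 3α-allyl-2β-(hydroxymethyl)-3β-methylcyclopentan-1β-ol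
Conditions: 30 % H2O2, KF, KHCO3, THF/MeOH, rt
Reagents that add atoms: hydrogen peroxide, OO
Why: The Tamao–Fleming oxidation replaces the C6–Si bond by C6–OH and frees O4, which removes the temporary ring and touches no stereocentre.

Step 5
Reactants: 7 3α-allyl-2β-(hydroxymethyl)-3β-methylcyclopentan-1β-ol
Product: 8 3α-allyl-3β-methyl-2β-[(triethylsilyloxy)methyl]cyclopentan-1β-ol
Conditions: TESCl (1.05 equiv), imidazole, CH2Cl2, −20 °C
Reagents that add atoms: chlorotriethylsilane, CC[Si](Cl)(CC)CC
Why: Selective silylation relies on the faster reaction of the primary C6 hydroxyl compared with the secondary ring hydroxyl at low temperature with one equivalent of chlorosilane.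

Step 6
Reactants: 8 primary TES ether
Product: 9 3α-allyl-3β-methyl-2β-[(triethylsilyloxy)methyl]cyclopentan-1-one
Conditions: Dess–Martin periodinane, pyridine, CH2Cl2, 0 °C
Reagents that add atoms: none
Why: The buffered Dess–Martin oxidation gives the C4 ketone under non-epimerising conditions, and enolisation towards C5 is slowed by the adjacent quaternary C1.

Step 7
Reactants: 9 cyclopentanone; 10 isopropylmagnesium chloride
Product: 11 3α-allyl-1α-isopropyl-3β-methyl-2β-[(triethylsilyloxy)methyl]cyclopentan-1β-ol
Conditions: LaCl3·2LiCl (1 equiv), THF, −78 to −40 °C; aq. NH4Cl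
Reagents that add atoms: isopropylmagnesium chloride, CC(C)[Mg]Cl
Why: The lanthanide-promoted Grignard 1,2-addition suppresses enolisation and β-hydride reduction, and the nucleophile attacks the α face anti to the adjacent C5–CH2OTES group and the C1 methyl, which sets C4 (OH β, i-Pr α).

Step 8
Reactants: 11 tertiary alcohol
Product: 13 C9 aldehyde (C1–CH2–CHO arm; 4β-OH; 6-OTES), via secondary ozonide 12 (not isolated)
Conditions: O3, CH2Cl2, −78 °C; PPh3, −78 °C to rt
Reagents that add atoms: ozone, [O-][O+]=O
Why: Ozonolysis (Criegee mechanism) of the only C=C bond with reductive work-up cuts the allyl group back to the C10–C9 aldehyde arm without touching a stereocentre.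

Step 9
Reactants: 13 C9 aldehyde; 14 ethyl 2-[bis(2,2,2-trifluoroethoxy)phosphoryl]propanoate
Product: 15 ethyl (Z)-enoate (C10–C9H=C8(CH3)–C7O2Et; C10 cis to C7)
Conditions: KHMDS, 18-crown-6, THF, −78 °C
Reagents that add atoms: ethyl 2-[bis(2,2,2-trifluoroethoxy)phosphoryl]propanoate, CCOC(=O)C(C)P(=O)(OCC(F)(F)F)OCC(F)(F)F
Why: In the Still–Gennari variant of the Horner–Wadsworth–Emmons olefination, fast irreversible elimination from the kinetic adduct of the trifluoroethyl phosphonate gives the Z trisubstituted enoate, which places C10 and C7 cis as the ring needs.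

Step 10
Reactants: 15 ethyl (Z)-enoate
Product: 17 triol (C6H2OH; (Z)-C7H2OH; 4β-OH), via allylic alcohol TES ether 16 (not isolated)
Conditions: DIBAL-H (5 equiv), CH2Cl2, −78 °C; then 1 M HCl, THF, 0 °C
Reagents that add atoms: none
Why: DIBAL-H 1,2-reduction of the enoate keeps the Z geometry, and the dilute acid quench cleaves the labile primary TES ether, so both arms end as primary alcohols in one operation.

Step 11
Reactants: 17 triol
Product: 18 dialdehyde (C5–C6HO β; (Z)-enal C7HO on the α arm; 4β-OH)
Conditions: Dess–Martin periodinane (2.5 equiv), pyridine, CH2Cl2, 0 °C; used at once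
Reagents that add atoms: none
Why: A double Dess–Martin oxidation converts both primary alcohols to aldehydes and leaves the tertiary C4 alcohol untouched, and buffer and low temperature should preserve the Z enal and C5.

Step 12
Reactants: 18 dialdehyde
Product: 19 4β,6α-dihydroxy-5αH-dauc-8-en-7-one
Conditions: 2-(pentafluorophenyl)-6,7-dihydro-5H-pyrrolo[2,1-c][1,2,4]triazol-2-ium tetrafluoroborate (20 mol %), i-Pr2NEt (20 mol %), toluene, 5 mM, 40 °C
Reagents that add atoms: none
Why: Proposed new method: the carbene adds to the less hindered, conjugated C7 aldehyde, proton transfer gives a dienyl Breslow intermediate in which C7 is nucleophilic (a1 to d1 umpolung), C7 attacks the C6 aldehyde, and proton shift with loss of the carbene gives the acyloin, so that 18 is simply isomerised to 19. The closest known reaction types are the carbene-catalysed intramolecular (crossed) benzoin closures to five- and six-membered acyloins and the Stetter reactions in which enals act as acyl-anion donors under N-pentafluorophenyl triazolium catalysis; new here are the seven-membered ring and the enal/alkanal pairing. The cycloheptene closes by a 7-exo-trig attack of C7 on the C6 carbonyl, helped by the Z C8=C9 bond and the cyclopentane, which leave only four rotatable bonds between the reacting carbons. The one new stereocentre, C6, is under substrate control: the formyl group reacts in the rotamer with C6–H anti to C5–H and can be reached only from the side of the C1 arm, which puts O6 on the α face (equatorial), and because the benzoin addition is reversible this is also the thermodynamic epimer. The donor/acceptor selectivity follows from the shielding of C6 by the two fully substituted neighbours of C5 (C1 and C4) and from conjugation of the product ketone with C8=C9. The rival homoenolate or Stetter bond C6–C9 would give a trans-bicyclo[3.3.0]octane and is shut off by the trans arms.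

Step 13
Reactants: 20 4-hydroxybenzoic acid
Product: 22 4-(tert-butyldimethylsilyloxy)benzoic acid, via bis-silylated acid 21 (not isolated)
Conditions: TBSCl (2.2 equiv), imidazole, DMF, rt; then AcOH/THF/H2O, rt
Reagents that add atoms: tert-butyldimethylsilyl chloride, CC(C)(C)[Si](C)(C)Cl
Why: Exhaustive silylation followed by selective hydrolysis of the much more labile silyl ester gives the phenol-protected acid.

Step 14
Reactants: 19 4β,6α-dihydroxy-5αH-dauc-8-en-7-one; 22 4-(tert-butyldimethylsilyloxy)benzoic acid
Product: 23 6α-[4-(tert-butyldimethylsilyloxy)benzoyloxy]-4β-hydroxydauc-8-en-7-one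
Conditions: DCC, DMAP, CH2Cl2, rt to 35 °C
Reagents that add atoms: 4-(tert-butyldimethylsilyloxy)benzoic acid, OC(=O)c1ccc(O[Si](C)(C)C(C)(C)C)cc1
Why: The Steglich esterification acylates the only secondary hydroxyl (O6) while the tertiary C4 hydroxyl is too hindered to react, and C6 is already the more stable equatorial epimer.

Step 15
Reactants: 23 keto ester
Product: 24 6α-[4-(tert-butyldimethylsilyloxy)benzoyloxy]dauc-8-ene-4β,7β-diol
Conditions: NaBH4, CeCl3·7H2O, MeOH/THF, −78 °C
Reagents that add atoms: none
Why: The Luche reduction gives clean 1,2-reduction of the enone, and the small hydride attacks C7 axially from the α face, antiperiplanar to the axial C6–Hβ bond, to give the equatorial 7β alcohol trans to the equatorial 6α ester.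

Step 16
Reactants: 24 allylic alcohol
Product: 25 7β-triethylsilyl ether of 24
Conditions: TESCl, imidazole, DMAP (cat.), DMF, rt
Reagents that add atoms: chlorotriethylsilane, CC[Si](Cl)(CC)CC
Why: Silylation of the secondary allylic O7 (the tertiary O4 stays free) removes its hydrogen-bond directing effect and adds bulk to the β face for the next step.

Step 17
Reactants: 25 TES ether
Product: 26 8α,9α-epoxide of 25
Conditions: mCPBA, CH2Cl2, 0 °C
Reagents that add atoms: meta-chloroperoxybenzoic acid, OOC(=O)c1cccc(Cl)c1
Why: The Prilezhaev epoxidation of the only alkene should take place from the α face because the β face is shielded by the C1 methyl and the 7β-OTES group, which sets C8 and C9.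

Step 18
Reactants: 26 protected epoxide
Product: 27 target, 8α,9α-epoxy-4β,7β-dihydroxy-5αH-daucan-6α-yl 4-hydroxybenzoate
Conditions: Et3N·3HF, MeCN, rt
Reagents that add atoms: none
Why: Fluoride-mediated cleavage of the aryl TBS and secondary TES ethers under near-neutral conditions spares oxirane and ester and avoids an O6 to O7 acyl shift.

**Compound list**
1 | 3-methylcyclopent-2-en-1-one | CC1=CC(=O)CC1 | starting material
2 | (S)-3-methylcyclopent-2-en-1-ol | O[C@H]1CCC(C)=C1 | intermediate
3 | (bromomethyl)chlorodimethylsilane | C[Si](C)(Cl)CBr | starting material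
4 | (S)-3-methylcyclopent-2-enyl (bromomethyl)dimethylsilyl ether | BrC[Si](C)(C)O[C@H]1CCC(C)=C1 | intermediate
5 | allyltributylstannane | C=CC[Sn](CCCC)(CCCC)CCCC | starting material
6 | cis-fused 6-allyl-3,3,6-trimethyl-2-oxa-3-silabicyclo[3.3.0]octane (O4, C6, C1–CH3 β; allyl α) | C=CC[C@@]1(C)CC[C@@H]2O[Si](C)(C)C[C@H]12 | intermediate
7 | 3α-allyl-2β-(hydroxymethyl)-3β-methylcyclopentan-1β-ol | O[C@H]1CC[C@](C)(CC=C)[C@H]1CO | intermediate
8 | 3α-allyl-3β-methyl-2β-[(triethylsilyloxy)methyl]cyclopentan-1β-ol | O[C@H]1CC[C@](C)(CC=C)[C@H]1CO[Si](CC)(CC)CC | intermediate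
9 | 3α-allyl-3β-methyl-2β-[(triethylsilyloxy)methyl]cyclopentan-1-one | O=C1CC[C@](C)(CC=C)[C@H]1CO[Si](CC)(CC)CC | intermediate
10 | isopropylmagnesium chloride | CC(C)[Mg]Cl | starting material
11 | 3α-allyl-1α-isopropyl-3β-methyl-2β-[(triethylsilyloxy)methyl]cyclopentan-1β-ol | CC(C)[C@]1(O)CC[C@](C)(CC=C)[C@H]1CO[Si](CC)(CC)CC | intermediate
12 | secondary ozonide (1,2,4-trioxolane) of 11, epimers at the trioxolane carbon | CC(C)[C@]1(O)CC[C@](C)(CC2OCOO2)[C@H]1CO[Si](CC)(CC)CC | intermediate
13 | C9 aldehyde: 2-{3β-hydroxy-3α-isopropyl-1β-methyl-2β-[(triethylsilyloxy)methyl]cyclopentyl}acetaldehyde | CC(C)[C@]1(O)CC[C@](C)(CC=O)[C@H]1CO[Si](CC)(CC)CC | intermediate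
14 | ethyl 2-[bis(2,2,2-trifluoroethoxy)phosphoryl]propanoate | CCOC(=O)C(C)P(=O)(OCC(F)(F)F)OCC(F)(F)F | starting material
15 | ethyl (Z)-2-methylbut-2-enoate carrying the cyclopentyl unit of 13 at C4 | CC(C)[C@]1(O)CC[C@](C)(C/C=C(/C)C(=O)OCC)[C@H]1CO[Si](CC)(CC)CC | intermediate
16 | (Z)-allylic alcohol from 15, C6–OTES still in place | CC(C)[C@]1(O)CC[C@](C)(C/C=C(/C)CO)[C@H]1CO[Si](CC)(CC)CC | intermediate
17 | triol: C6H2OH (β arm), (Z)-C7H2OH (α arm), 4β-OH | CC(C)[C@]1(O)CC[C@](C)(C/C=C(/C)CO)[C@H]1CO | intermediate
18 | dialdehyde: C6HO (β arm on C5), (Z)-2-methylenal C7HO (α arm on C1), 4β-OH | CC(C)[C@]1(O)CC[C@](C)(C/C=C(/C)C=O)[C@H]1C=O | intermediate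
19 | 4β,6α-dihydroxy-5αH-dauc-8-en-7-one | CC(C)[C@]1(O)CC[C@]2(C)CC=C(C)C(=O)[C@H](O)[C@H]21 | intermediate
20 | 4-hydroxybenzoic acid | OC(=O)c1ccc(O)cc1 | starting material
21 | tert-butyldimethylsilyl 4-(tert-butyldimethylsilyloxy)benzoate | CC(C)(C)[Si](C)(C)OC(=O)c1ccc(O[Si](C)(C)C(C)(C)C)cc1 | intermediate
22 | 4-(tert-butyldimethylsilyloxy)benzoic acid | OC(=O)c1ccc(O[Si](C)(C)C(C)(C)C)cc1 | intermediate
23 | 6α-[4-(tert-butyldimethylsilyloxy)benzoyloxy]-4β-hydroxy-5αH-dauc-8-en-7-one | CC(C)[C@]1(O)CC[C@]2(C)CC=C(C)C(=O)[C@H](OC(=O)c3ccc(O[Si](C)(C)C(C)(C)C)cc3)[C@H]21 | intermediate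
24 | 6α-[4-(tert-butyldimethylsilyloxy)benzoyloxy]-5αH-dauc-8-ene-4β,7β-diol | CC(C)[C@]1(O)CC[C@]2(C)CC=C(C)[C@@H](O)[C@H](OC(=O)c3ccc(O[Si](C)(C)C(C)(C)C)cc3)[C@H]21 | intermediate
25 | 7β-triethylsilyl ether of 24 | CC(C)[C@]1(O)CC[C@]2(C)CC=C(C)[C@@H](O[Si](CC)(CC)CC)[C@H](OC(=O)c3ccc(O[Si](C)(C)C(C)(C)C)cc3)[C@H]21 | intermediate
26 | 8α,9α-epoxide of 25 | CC(C)[C@]1(O)CC[C@]2(C)C[C@@H]3O[C@]3(C)[C@@H](O[Si](CC)(CC)CC)[C@H](OC(=O)c3ccc(O[Si](C)(C)C(C)(C)C)cc3)[C@H]21 | intermediate
27 | 8α,9α-epoxy-4β,7β-dihydroxy-5αH-daucan-6α-yl 4-hydroxybenzoate (CNP0290052.1) | CC(C)[C@]1(O)CC[C@]2(C)C[C@@H]3O[C@]3(C)[C@@H](O)[C@H](OC(=O)c3ccc(O)cc3)[C@H]21 | target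

Total step count: 18. Longest linear sequence: 17 (steps 1–12 and 14–18).

**Steps most likely to fail**
1. Step 12 (Proposed new method). The bond between the bulky Breslow carbon and the strongly shielded C6 aldehyde may form too slowly. Z to E isomerisation of the enal by reversible conjugate addition of the carbene, or β-protonation of the homoenolate, could then drain the substrate. Fallback with known chemistry: the route sets out from 18 and uses a low-valent titanium pinacol coupling (interrupted McMurry; TiCl3(DME)1.5, Zn–Cu, DME, slow addition). This should give 5αH-dauc-8-ene-4β,6α,7α-triol F1, with both oxygens bound to the metal on the open α face. MnO2 then oxidises only the allylic C7 hydroxyl, and the route is rejoined at 19.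
2. Step 3. Allyl may be transferred to the primary α-silyl radical before ring closure. Capture of the hindered tertiary C1 radical by the stannane may also be too slow, so that the chain collapses. Fallback: the route sets out from 4 and uses a cobalt-catalysed tandem radical cyclisation/cross-coupling with allylmagnesium chloride (CoCl2(dppp), THF, −40 to 0 °C). Here the tertiary radical is taken up by an allylcobalt species and the quaternary centre is made by reductive elimination instead of SH2′ on tin. The route is rejoined at 6, and no new compound is made.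
3. Step 15. Facial selectivity at C7 may be poor, or the acyl group may shift from O6 to O7 during reduction. Fallback: the route sets out from 19, before esterification. A hydroxyl-directed Evans–Saksena reduction (Me4NBH(OAc)3, MeCN/AcOH, −20 °C) lets the O6-bound borohydride deliver hydride inside the molecule on the α face. This should give 5αH-dauc-8-ene-4β,6α,7β-triol F2. Selective silylation of the less hindered allylic O7 (TESCl, imidazole, −20 °C) gives 7β-(triethylsilyloxy)-5αH-dauc-8-ene-4β,6α-diol F3. Steglich esterification with 22 rejoins the route at 25.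

**Further compounds**
F1 | step 12 | 5αH-dauc-8-ene-4β,6α,7α-triol | CC(C)[C@]1(O)CC[C@]2(C)CC=C(C)[C@H](O)[C@H](O)[C@H]21
F0 | step 3 | none | none
F2 | step 15 | 5αH-dauc-8-ene-4β,6α,7β-triol | CC(C)[C@]1(O)CC[C@]2(C)CC=C(C)[C@@H](O)[C@H](O)[C@H]21
F3 | step 15 | 7β-(triethylsilyloxy)-5αH-dauc-8-ene-4β,6α-diol | CC(C)[C@]1(O)CC[C@]2(C)CC=C(C)[C@@H](O[Si](CC)(CC)CC)[C@H](O)[C@H]21
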